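The six-membered ring C1–C6 is cut at C1–C6 and C4–C5 into a furan and a two-carbon ketene equivalent. The quaternary carbinol C1 with its CH2O arm (C7) is the masked 2-position of a furfuryl ester, and the cis oxygens on C1, C2 and C5 correspond to the bridge and exo substituents of an oxanorbornene. One enantioselective Diels–Alder reaction of furfuryl benzoate with 2-bromoacrolein forms both bonds, closes the carbocycle as a 7-oxabicyclo[2.2.1]heptene and fixes C1 and C4; the furan oxygen becomes the C1 hydroxyl. The diene already carries the target's C7 benzoate; the dienophile supplies C5 and C6.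

Key step: step 3

Remark 1: atom labels C1–C7 are those of the target (C1 = C(OH)CH2OBz, C7 = its CH2, C2 = CHOBz, C3=C4, C5 and C6 = CHOAc, C6 next to C1). They are kept for all bicyclic intermediates, in which an oxygen bridges C1 and C4; exo means on the side of that bridge. Bz = benzoyl, Ac = acetyl.

Remark 2 (assumption): the catalyst antipode written in step 3 is the one expected to give the (1R,2S,4S) adduct, by analogy with the sense of induction of this catalyst type with simple dienes. If the substituted furan responds in the opposite sense, the mirror-image catalyst is used and nothing else changes.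

Step 1
Reactants: 1 furfuryl alcohol; 2 benzoyl chloride
Product: 3 furfuryl benzoate (furan-2-ylmethyl benzoate)
Conditions: Et3N, DMAP (cat.), CH2Cl2, 0 °C to rt
Reagents that add atoms: none
Why: O-acylation of a primary alcohol by an acid chloride (nucleophilic acyl substitution) under amine buffering, so that the acid-sensitive furan never meets free HCl; no stereocentre is formed.

Step 2
Reactants: 4 acrolein
Product: 6 2-bromoacrolein, via 2,3-dibromopropanal 5 (not isolated)
Conditions: Br2, CH2Cl2, −78 to 0 °C; then Et3N, 0 °C; distilled, used fresh
Reagents that add atoms: bromine, BrBr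
Why: Electrophilic bromine addition to the alkene followed by base-induced E1cB loss of HBr through the acidic α-hydrogen, the standard bromination–dehydrobromination route to a 2-haloenal.

Step 3
Reactants: 3 furfuryl benzoate; 6 2-bromoacrolein
Product: 7 [(1R,2S,4S)-2-bromo-2-formyl-7-oxabicyclo[2.2.1]hept-5-en-1-yl]methyl benzoate (oxygen bridge C1–C4, C2=C3 alkene, C5 = CH2, C6 = C(Br)CHO, formyl exo, bromine endo)
Conditions: (R)-2-butyl-4-(1H-indol-3-ylmethyl)-3-tosyl-1,3,2-oxazaborolidin-5-one (10 mol%, from N-tosyl-(R)-tryptophan and BuB(OH)2), 3 (2 equiv), CH2Cl2, −78 °C; cold silica filtration, used at once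
Reagents that add atoms: none
Why: The boron Lewis acid binds the formyl oxygen of 2-bromoacrolein, and the furan adds suprafacially through its two α-carbons in a concerted but asynchronous [4+2] cycloaddition. The closest known reaction is the enantioselective Diels–Alder addition of furan itself to 2-haloacroleins under this class of oxazaborolidinone; the 2-substituted furan is a further member of the same substrate class. The carbocycle C1–C6 closes by intermolecular cycloaddition, with C4–C5 bonding ahead of C1–C6, and the furan oxygen is left as the C1–O–C4 bridge. C1 and C4 are set together by the catalyst, whose indole ring covers one face of the bound s-cis enal, while C6 follows the usual preference of 2-haloacroleins for formyl exo and is erased in step 4. The step needs ortho regiochemistry, which frontier-orbital matching should provide: the largest diene HOMO lobe sits on the furan carbon that carries no substituent and pairs with the CH2 end of the enal. It also needs cycloaddition to outpace conjugate alkylation at that carbon and cycloreversion, for which the low temperature, the mild Lewis acid and the slightly electron-poor benzoyloxymethyl furan are chosen.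

Step 4
Reactants: 7 Diels–Alder adduct
Product: 9 [(1R,4S)-2-oxo-7-oxabicyclo[2.2.1]hept-5-en-1-yl]methyl benzoate (C6 ketone), via hydroxy aldehyde 8 (not isolated)
Conditions: NaHCO3, THF/H2O, 0 °C to rt; then NaIO4, rt
Reagents that add atoms: water, O
Why: Base-mediated hydrolysis of the tertiary α-bromo aldehyde (the hydrate oxygen displaces bromide from the rear through an epoxy hemiacetal) gives the α-hydroxy aldehyde, whose hydrate undergoes periodate (Malaprade) cleavage to the ketone and formic acid, all at or below room temperature so that the benzoate and the cycloreversion-prone bicycle survive; the C6 stereocentre is removed.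

Step 5
Reactants: 9 bicyclic enone-type ketone
Product: 10 C2,C3-exo,exo-diol: (5,6-exo-dihydroxy-2-oxo-7-oxabicyclo[2.2.1]hept-1-yl)methyl benzoate, both hydroxyls on the side of the oxygen bridge
Conditions: OsO4 (2 mol%), N-methylmorpholine N-oxide, acetone/H2O, 0 °C to rt
Reagents that add atoms: osmium tetroxide, O=[Os](=O)(=O)=O; N-methylmorpholine N-oxide, C[N+]1([O-])CCOCC1; water, O
Why: Catalytic osmium tetroxide cis-dihydroxylation with N-oxide reoxidant; the reagent adds to the strained C2=C3 bond from the convex exo face, so C2–OH and C3–OH are both set cis to the oxygen bridge (the future C1 hydroxyl).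

Step 6
Reactants: 10 keto diol; 2 benzoyl chloride (2 equiv and a small excess)
Product: 11 tribenzoate ketone (10 with C2–OBz and C3–OBz, both exo)
Conditions: pyridine, DMAP (cat.), CH2Cl2, 0 °C to rt
Reagents that add atoms: none
Why: Exhaustive O-benzoylation under nucleophilic catalysis; no differentiation of the diol is needed because the C2 ester is the target's benzoate and the C3 ester is the leaving group of step 10.

Step 7
Reactants: 11 tribenzoate ketone
Product: 13 C5-exo-hydroxy ketone (11 carrying OH at C5 on the bridge side), via sodium enolate 12 (not isolated)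
Conditions: NaN(SiMe3)2, THF, −78 °C; 2-(phenylsulfonyl)-3-phenyloxaziridine, −78 °C; AcOH quench at −78 °C
Reagents that add atoms: 2-(phenylsulfonyl)-3-phenyloxaziridine, O=S(=O)(c1ccccc1)N1OC1c1ccccc1
Why: Enolate hydroxylation with an N-sulfonyloxaziridine (Davis oxidation): only C5 can be deprotonated because C1 is quaternary, and the oxidant meets the enolate on the exo face, the endo face being screened by the C2–C3 bridge, so C5–OH is set cis to the oxygen bridge; −78 °C keeps the enolate from expelling the bridge oxygen.

Step 8
Reactants: 13 C5-exo-hydroxy ketone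
Product: 14 C5-exo,C6-endo-diol (13 with C6=O reduced; C6–OH trans to the oxygen bridge and to C5–OH)
Conditions: NaBH4, MeOH/CH2Cl2, −40 °C
Reagents that add atoms: none
Why: Borohydride reduction of the ketone; hydride reaches C6 from the exo face (the endo face lies inside the cage under C2), which sets C6–OH endo, trans to the C1 and C5 oxygens.

Step 9
Reactants: 14 bicyclic diol
Product: 15 bromo triol: cyclohexane with C1(OH)(CH2OBz), C2–OBz, C3–OBz, C4–Br, C5–OH, C6–OH; C1–OH, C2–O, C3–O and C5–O on one face, C4–Br and C6–OH on the other
Conditions: BBr3 (5 equiv), CH2Cl2, −78 to 0 °C; ice-water quench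
Reagents that add atoms: boron tribromide, BrB(Br)Br
Why: Lewis acid cleavage of a strained bicyclic ether: boron binds the bridge oxygen and bromide opens it by SN2 at C4, the only secondary ether carbon, with inversion, whereas C1 is quaternary, flanked by three oxygenated carbons and, with C6–O held as a borate, has no ester placed anti to the bridge to assist its ionisation; the bridge oxygen is released as the C1 hydroxyl.

Step 10
Reactants: 15 bromo triol
Product: 16 triol: cyclohex-3-ene with C1(OH)(CH2OBz), C2–OBz, C5–OH, C6–OH; C1–OH, C2–OBz and C5–OH cis, C6–OH trans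
Conditions: Zn dust (activated), EtOH, 70 °C
Reagents that add atoms: none
Why: Zinc-mediated reductive β-elimination of a vicinal bromo ester (the Fischer–Zach type of alkene formation): the carbanion equivalent generated at C4 expels the C3 benzoate and not the free C5 hydroxyl, a far poorer leaving group, so the double bond can only form at C3=C4 and the C4 configuration is irrelevant.

Step 11
Reactants: 16 triol
Product: 17 target
Conditions: Ac2O, pyridine, DMAP (cat.), CH2Cl2, 0 °C to rt
Reagents that add atoms: acetic anhydride, CC(=O)OC(C)=O
Why: O-Acetylation with nucleophilic catalysis takes the two secondary hydroxyls at C5 and C6, while the tertiary C1 hydroxyl, buried between three substituted carbons, should stay free under these mild conditions; no stereocentre changes.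

Compound list
1 | furfuryl alcohol | OCc1ccco1 | starting material
2 | benzoyl chloride | O=C(Cl)c1ccccc1 | starting material
3 | furfuryl benzoate | O=C(OCc1ccco1)c1ccccc1 | intermediate
4 | acrolein | C=CC=O | starting material
5 | 2,3-dibromopropanal (racemic, not isolated) | O=CC(Br)CBr | intermediate
6 | 2-bromoacrolein | C=C(Br)C=O | intermediate
7 | [(1R,2S,4S)-2-bromo-2-formyl-7-oxabicyclo[2.2.1]hept-5-en-1-yl]methyl benzoate, formyl exo | O=C[C@]1(Br)C[C@H]2C=C[C@]1(COC(=O)c1ccccc1)O2 | intermediate
8 | hydroxy aldehyde: 7 with Br replaced by OH (C6–OH exo, CHO endo), not isolated | O[C@]1(C=O)C[C@H]2C=C[C@]1(COC(=O)c1ccccc1)O2 | intermediate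
9 | [(1R,4S)-2-oxo-7-oxabicyclo[2.2.1]hept-5-en-1-yl]methyl benzoate (C6 ketone) | O=C1C[C@H]2C=C[C@]1(COC(=O)c1ccccc1)O2 | intermediate
10 | keto diol: 9 with exo-OH at C2 and C3 | O=C1C[C@H]2[C@H](O)[C@H](O)[C@]1(COC(=O)c1ccccc1)O2 | intermediate
11 | tribenzoate ketone: 10 with C2–OBz and C3–OBz | O=C1C[C@H]2[C@H](OC(=O)c3ccccc3)[C@H](OC(=O)c3ccccc3)[C@]1(COC(=O)c3ccccc3)O2 | intermediate
12 | sodium C5=C6 enolate of 11 (not isolated) | [Na+].[O-]C1=C[C@H]2[C@H](OC(=O)c3ccccc3)[C@H](OC(=O)c3ccccc3)[C@]1(COC(=O)c3ccccc3)O2 | intermediate
13 | C5-exo-hydroxy ketone | O=C1[C@H](O)[C@H]2[C@H](OC(=O)c3ccccc3)[C@H](OC(=O)c3ccccc3)[C@]1(COC(=O)c3ccccc3)O2 | intermediate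
14 | C5-exo,C6-endo-diol (bicyclic tribenzoate) | O[C@H]1[C@H](O)[C@H]2[C@H](OC(=O)c3ccccc3)[C@H](OC(=O)c3ccccc3)[C@]1(COC(=O)c3ccccc3)O2 | intermediate
15 | bromo triol (C4–Br trans to C1–OH; C1, C5, C6 hydroxyls; C2, C3, C7 benzoates) | O[C@H]1[C@H](O)[C@@H](Br)[C@H](OC(=O)c2ccccc2)[C@H](OC(=O)c2ccccc2)[C@@]1(O)COC(=O)c1ccccc1 | intermediate
16 | 5,6-di-O-deacetyl derivative of the target (C1, C5, C6 triol; C2 and C7 benzoates; C3=C4) | O[C@H]1[C@H](O)C=C[C@H](OC(=O)c2ccccc2)[C@@]1(O)COC(=O)c1ccccc1 | intermediate
17 | target | CC(=O)O[C@@H]1C=C[C@H](OC(=O)c2ccccc2)[C@@](O)(COC(=O)c2ccccc2)[C@H]1OC(C)=O | target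

Total step count: 11. Longest linear sequence: 10 steps (steps 1 and 3–11); step 2 is a one-step side branch.

Steps most likely to fail

Step 3. What may go wrong: loss of enantiofacial discrimination once the diene carries the substituent that becomes the quaternary bridgehead, so that both antipodes form. The fallback sets out from 3 and 6 and returns at 9, and it moves absolute control from the catalyst to a resolution. The cycloaddition is run with the racemic form of the same oxazaborolidinone, which should give 7 together with the enantiomeric adduct F1. The mixture is taken through the hydrolysis–periodate sequence of step 4, passing through 8 and the enantiomeric hydroxy aldehyde F2 (not isolated), to ketone 9 together with the enantiomeric ketone F3. Ketone 9 is then separated from F3 by preparative chromatography on a cellulose tris(3,5-dimethylphenylcarbamate) phase, and the route continues from 9.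

Step 9. What may go wrong: opening at the wrong ether carbon through rear-side assistance by the C7 benzoate at C1, or ester cleavage by the strong Lewis acid before the electron-poor ether reacts. The fallback sets out from 14 and returns at 16; a soft sulfur nucleophile under mild zinc catalysis replaces bromide, and a sulfone-based elimination replaces zinc. Treatment of 14 with PhSSiMe3, ZnI2 and tetrabutylammonium iodide (ClCH2CH2Cl, rt) should open the bridge by SN2 attack of thiolate at C4 and silylate the hydroxyls, giving the tris(trimethylsilyl) ether sulfide F4 (not isolated). Dilute aqueous HCl in THF removes the silyl groups to give the triol sulfide F5, and mCPBA (CH2Cl2, 0 °C) gives the sulfone F6. SmI2 (THF/DMPU, −78 °C to rt) then effects a Julia–Lythgoe-type reductive elimination of the β-benzoyloxy sulfone, the C3 benzoate leaving in preference to the free C5 hydroxyl, to give 16.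

Step 4. What may go wrong: the aldehyde hydrate rearranges (hydride shift to the acid, or α-ketol ring expansion of the hydroxy aldehyde) faster than it is cleaved. The fallback sets out from 7 and returns at 9. The aldehyde is removed at once by NaBH4 reduction (MeOH/CH2Cl2, −78 to 0 °C) to the bromohydrin F7. DBU (CH2Cl2, rt) closes the spiro-epoxide F8 by internal displacement of the tertiary bromide. H5IO6 (THF/H2O, 0 °C) cleaves the epoxide through its diol to ketone 9 and formaldehyde.

Further compounds
F1 | step 3 | enantiomeric adduct (mirror image of 7) | O=C[C@@]1(Br)C[C@@H]2C=C[C@@]1(COC(=O)c1ccccc1)O2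
F2 | step 3 | enantiomeric hydroxy aldehyde (mirror image of 8, not isolated) | O[C@@]1(C=O)C[C@@H]2C=C[C@@]1(COC(=O)c1ccccc1)O2
F3 | step 3 | enantiomeric ketone (mirror image of 9) | O=C1C[C@@H]2C=C[C@@]1(COC(=O)c1ccccc1)O2
F4 | step 9 | tris(trimethylsilyl) ether sulfide (C4–SPh trans to C1–O; C1, C5, C6 silyl ethers; not isolated) | C[Si](C)(C)O[C@H]1[C@H](O[Si](C)(C)C)[C@@H](Sc2ccccc2)[C@H](OC(=O)c2ccccc2)[C@H](OC(=O)c2ccccc2)[C@@]1(O[Si](C)(C)C)COC(=O)c1ccccc1
F5 | step 9 | triol sulfide (15 with SPh in place of Br) | O[C@H]1[C@H](O)[C@@H](Sc2ccccc2)[C@H](OC(=O)c2ccccc2)[C@H](OC(=O)c2ccccc2)[C@@]1(O)COC(=O)c1ccccc1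
F6 | step 9 | triol sulfone (15 with SO2Ph in place of Br) | O[C@H]1[C@H](O)[C@@H](S(=O)(=O)c2ccccc2)[C@H](OC(=O)c2ccccc2)[C@H](OC(=O)c2ccccc2)[C@@]1(O)COC(=O)c1ccccc1
F7 | step 4 | bromohydrin (7 with CH2OH in place of CHO; CH2OH exo, Br endo) | OC[C@]1(Br)C[C@H]2C=C[C@]1(COC(=O)c1ccccc1)O2
F8 | step 4 | spiro-epoxide at C6 (epoxide oxygen exo, CH2 endo) | C1O[C@@]12C[C@H]3C=C[C@]2(COC(=O)c4ccccc4)O3
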